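## The problem

The target is a germacranolide-type ten-membered carbocycle (C1–C10) with a Z trisubstituted alkene at C1=C10 and an E trisubstituted alkene at C4=C5. An α-methylene-γ-butyrolactone is trans-fused across C6–C7 (lactone oxygen on C6, C11 on C7, carbonyl C12, methylene C13). Four contiguous stereocentres run from C6 to C9: the lactone carbinol C6, the tertiary alcohol C7 at the ring fusion, C8 carrying the (2S,3R)-2,3-dimethyloxirane-2-carboxylate, and the free allylic alcohol C9. C8 and C9 form a cis-diol pair that can come from the chiral pool, and C6 can control C7 through the lactone ring. The open stereochemical task is therefore to relate C6 to C8/C9 across C7. The 1,5-diene in a medium ring is prone to acid-induced transannular cyclisation and to Cope rearrangement on heating. The methylene lactone is a Michael acceptor, the β-hydroxy lactone can undergo retro-aldol cleavage under base, the epoxy ester does not tolerate strong acid or nucleophiles, and an acyl group on O8 can migrate under base. The enabling feature is that C7 carries C11 and that C11 is tied back through C12 and the lactone oxygen to the neighbouring C6. An acrylate on O6 already contains C11–C13, so with C7 as a ketone an α-metallated acrylate can be delivered across this five-atom loop. That one operation makes the C7–C11 bond, the C7 stereocentre, the lactone ring and the exocyclic methylene.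

## Retrosynthesis

**C8 ester (38 ⇒ 37 ⇒ 31 + 35).** The C8–O acyl bond is cut last. Carrying the epoxy ester earlier would expose it to divalent chromium and DDQ, and epoxidising a C8 tiglate late would have to compete with the two electron-rich ring alkenes. Alcohol 31 lacks the two side-chain stereocentres; acid 35 comes from tiglic acid 32 through alcohol 33 and epoxy alcohol 34, where a Sharpless epoxidation sets both centres. The forward reaction must acylate a hindered secondary hydroxyl beside a free tertiary one, and the last silyl ether (37 → 38) must leave without base.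

**Lactone annulation (31 ⇒ 30 ⇒ 29).** After selective unmasking of O8, the C7–C11 bond is cut, which opens the lactone to the 2-bromoacrylate of α-acyloxy ketone 29. Cutting O6–C12 instead would need an intermolecular acrylate-anion addition to a hindered ketone with no facial bias. Cutting C11=C13 would need base-mediated methylenation of a β-hydroxy lactone that can undergo retro-aldol cleavage. Precursor 29 has one ring, one stereocentre and one C–C bond fewer than 30. The forward step must insert the metal into the C–Br bond chemoselectively, close 5-exo, and choose the ketone face that gives the trans-fused lactone.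

**C7 oxidation level and O6 ester (29 ⇒ 28 ⇒ 27 ⇒ 25 + 26).** The ketone is traced to a PMB-protected carbinol, the only group removable beside TES, TBS and the bromoacrylate. The ester is traced to alcohol 25 and 2-bromoacrylic acid 26. The C6–O bond is formed with inversion (Mitsunobu), because the ring closure is expected to give the C6 epimer; the other epimer would be esterified with retention, so both outcomes converge on 27.

**Ten-membered ring (25 ⇒ 24).** The C5–C6 bond is cut to alkenyl iodide–aldehyde 24, closed by a Nozaki–Hiyama–Kishi reaction. A C2–C3 closure would be an sp3–sp3 macrocyclisation without a good method, and metathesis at C4=C5 is unreliable for an E trisubstituted alkene in a ten-membered ring. Precursor 24 is acyclic with both alkene geometries fixed. The forward step needs high dilution and retention of the E geometry.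

**C6 carbon (24 ⇒ 23 ⇒ 22 ⇒ 21 ⇒ 15 + 19).** The C6–C7 bond is cut to aldehyde 15 and the hydroxymethyl-anion equivalent 20, generated from stannane 19 (made from 16 and 17). The PMB group arrives on O6 and is moved to O7 through acetal 22, which frees C6 for oxidation. The C7 centre made here is later oxidised; it only serves to direct the ring closure.

**C3–C5 unit (15 ⇒ 14 ⇒ 12 ⇒ 11 ⇒ 8 + 9).** The C2–C3 bond is cut to allylic bromide 8 and 1-(trimethylsilyl)propyne 9. Carboalumination–iodination of alkyne 12 supplies the C4 methyl group and the E alkenyl iodide in one step. The temporary primary TES ether on O7 is oxidised directly to aldehyde 15.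

**Ring opening of the chiral pool (8 ⇒ 7 ⇒ 6 ⇒ 3 ⇒ 2 ⇒ 1).** C10, C1, C2, C7, C8 and C9 are the six ring carbons of toluene cis-dihydrodiol 1. Cutting the ring between C2 and C7 (dihydroxylation, periodate) leaves the C1=C10 alkene Z because it was cis in the ring, and C8/C9 arrive with the correct absolute configuration. The forward sequence must distinguish O8 from O9 (TES then TBS, 2 and 3) and the two primary alcohols of diol 6 (allylic bromide 7, then silyl ether 8).

## Roads not taken

**Alternative 1:** The cut is a temporary transannular C4–C9 bond. A bicyclic substrate with a tertiary C9 alkoxide and a C5 sulfonate would fragment (Wharton/Grob) to the ten-membered dienone A1, creating the C9 ketone and the E C4=C5 alkene.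
- Merits: the alkene geometry follows stereospecifically from the anti-periplanar arrangement, no high dilution is needed, and this fragmentation is the classical entry to germacranes.
- Weak points: the substrate must already carry the fully substituted C7 with its three-carbon side chain and the C6 and C8 oxygens in the correct relative configuration on a decalin. After fragmentation the C9 ketone, conjugated to the Z alkene, must be reduced stereoselectively. The lactone still has to be made by acetonide removal under acid and oxidation of C12.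
- Comparison: for forming the medium ring this route is more dependable than a chromium-mediated macrocyclisation. The chosen plan sets against it a chiral-pool start that delivers C8, C9 and the Z alkene in the first three steps, and a key step that finishes C7, the lactone and the methylene together.

**Alternative 2:** The cut is the C7–C8 bond. Low-valent titanium (TiCl3, Zn–Cu couple) would couple a C7 ketone with a C8 aldehyde to give diol A2, forming the ring and both carbinol centres.
- Merits: high convergence, since the acyclic keto aldehyde is assembled from two halves, and the tertiary carbinol appears directly with its carbon substituent.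
- Weak points: two stereocentres must be controlled in a pinacol coupling whose diastereoselectivity in medium rings is hard to predict. Low-valent titanium can deoxygenate the diol or attack the allylic C6 and C9 oxygens. The C11 unit arrives as a protected 1,3-diol that must still be desymmetrised, oxidised, lactonised and eliminated.
- Comparison: this route reaches a ten-membered ring in fewer steps. The chosen plan answers with one new stereocentre per ring-forming step, each under a defined control element, and with a key-step product that already is the methylene lactone.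

**Alternative 3:** The cut is the C3–C4 bond. Hydroboration of a terminal C2=C3 vinyl group with 9-BBN and coupling with a C4 alkenyl iodide under PdCl2(dppf)/Cs2CO3 would give hydroxy lactone A3.
- Merits: the lactone and the C6/C7 centres are set before ring closure, the macrocyclisation creates no stereocentre, and the palladium chemistry tolerates the functionality.
- Weak points: closure of a strained ten-membered ring by alkyl–alkenyl coupling is rarely shown. Hydroboration must select one alkene of a Z diene. A3 still lacks C13, and methylenating a β-hydroxy lactone with a tertiary carbinol risks retro-aldol cleavage.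
- Comparison: in stereochemical security at C6 and C7 this route is better. The chosen plan offers instead methylene and lactone in one step, and the same chromium chemistry for both ring closures.

Key step: step 19

Assumption: diol 1 and tributyl(iodomethyl)stannane 16 are taken as purchasable; the acetal carbon of 22 forms as an inconsequential mixture of epimers and is left undefined.

## Route

Step 1
Reactants: 1 (1S,2R)-3-methylcyclohexa-3,5-diene-1,2-diol
Product: 2 (1R,6S)-2-methyl-6-[(triethylsilyl)oxy]cyclohexa-2,4-dien-1-ol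
Conditions: TESCl (1.05 equiv), imidazole, DMF, −40 °C
Reagents that add atoms: chlorotriethylsilane, CC[Si](Cl)(CC)CC
Why: Regioselective silylation; in arene cis-dihydrodiols the hydroxyl distal to the ring substituent is the less hindered one and reacts first with silyl chlorides, and low temperature with one equivalent keeps the reaction at the mono-ether.

Step 2
Reactants: 2 mono-TES ether
Product: 3 tert-butyl(dimethyl){[(1R,6S)-2-methyl-6-[(triethylsilyl)oxy]cyclohexa-2,4-dien-1-yl]oxy}silane
Conditions: TBSOTf, 2,6-lutidine, CH2Cl2, −78 °C → 0 °C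
Reagents that add atoms: tert-butyldimethylsilyl trifluoromethanesulfonate, CC(C)(C)[Si](C)(C)OS(=O)(=O)C(F)(F)F
Why: Silyl triflate silylation of the remaining hindered allylic hydroxyl; the hindered base and low temperature avoid acid-induced aromatisation of the diene.

Step 3
Reactants: 3 bis-silyl diene
Product: 6 (2Z,4R,5S)-4-[(tert-butyldimethylsilyl)oxy]-3-methyl-5-[(triethylsilyl)oxy]hex-2-ene-1,6-diol, via cyclohexenediol 4 (not isolated), via dialdehyde 5 (not isolated)
Conditions: OsO4 (2 mol %), NMO, acetone–H2O, 0 °C; NaIO4, NaHCO3, rt; then NaBH4, EtOH, 0 °C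
Reagents that add atoms: N-methylmorpholine N-oxide, C[N+]1([O-])CCOCC1; water, O
Why: Upjohn dihydroxylation should take the disubstituted ring alkene (future C2 and C7), which is less shielded than the methyl-bearing alkene next to the TBS ether, anti to the neighbouring silyloxy group. Periodate glycol cleavage opens the ring and borohydride reduces both aldehydes, the enal by 1,2-addition. The two transient carbinol centres are destroyed and the C1=C10 alkene keeps the Z geometry it had in the ring.

Step 4
Reactants: 6 diol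
Product: 7 (2S,3R,4Z)-6-bromo-3-[(tert-butyldimethylsilyl)oxy]-4-methyl-2-[(triethylsilyl)oxy]hex-4-en-1-ol
Conditions: NBS, Me2S, CH2Cl2, −20 °C → 0 °C
Reagents that add atoms: N-bromosuccinimide, O=C1CCC(=O)N1Br
Why: Corey–Kim halogenation; the sulfonium reagent converts allylic alcohols into bromides under neutral conditions with retention of alkene geometry, while the saturated primary alcohol is returned on work-up.

Step 5
Reactants: 7 bromo alcohol
Product: 8 (2Z,4R,5S)-1-bromo-4-[(tert-butyldimethylsilyl)oxy]-3-methyl-5,6-bis[(triethylsilyl)oxy]hex-2-ene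
Conditions: TESOTf, 2,6-lutidine, CH2Cl2, −78 °C
Reagents that add atoms: triethylsilyl trifluoromethanesulfonate, CC[Si](CC)(CC)OS(=O)(=O)C(F)(F)F
Why: Silylation of the primary alcohol with a silyl triflate and a non-nucleophilic base, which does not displace the allylic bromide.

Step 6
Reactants: 8 allylic bromide; 9 1-(trimethylsilyl)propyne
Product: 11 (5Z,7R,8S)-7-[(tert-butyldimethylsilyl)oxy]-6-methyl-8,9-bis[(triethylsilyl)oxy]-1-(trimethylsilyl)non-5-en-1-yne, via propargyllithium reagent 10 (not isolated)
Conditions: 9, n-BuLi, THF, −78 °C; then 8, −78 °C → −20 °C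
Reagents that add atoms: none
Why: Lithiated 1-(trimethylsilyl)propyne alkylates primary allylic bromides at its propargylic carbon by SN2 substitution; the silyl group suppresses allenyl products and the C2–C3 bond is formed without touching the Z alkene.

Step 7
Reactants: 11 silylated enyne
Product: 12 (5Z,7R,8S)-7-[(tert-butyldimethylsilyl)oxy]-6-methyl-8,9-bis[(triethylsilyl)oxy]non-5-en-1-yne
Conditions: K2CO3, MeOH, 0 °C
Reagents that add atoms: none
Why: Base-catalysed methanolysis of the alkynyl C–Si bond; alkyl silyl ethers are stable to carbonate in methanol at this temperature.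

Step 8
Reactants: 12 terminal alkyne
Product: 14 (1E,5Z,7R,8S)-7-[(tert-butyldimethylsilyl)oxy]-1-iodo-2,6-dimethyl-8,9-bis[(triethylsilyl)oxy]nona-1,5-diene, via alkenylalane 13 (not isolated)
Conditions: Me3Al, Cp2ZrCl2 (20 mol %), H2O, CH2Cl2, −23 °C; then iodine, THF, −23 °C → 0 °C
Reagents that add atoms: trimethylaluminium, C[Al](C)C; iodine, [I][I]
Why: Negishi zirconium-catalysed carboalumination (water-accelerated variant) adds methyl and aluminium syn across the alkyne with methyl on the internal carbon, and iodinolysis with retention gives the E alkenyl iodide.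

Step 9
Reactants: 14 alkenyl iodide
Product: 15 (2R,3R,4Z,8E)-3-[(tert-butyldimethylsilyl)oxy]-9-iodo-4,8-dimethyl-2-[(triethylsilyl)oxy]nona-4,8-dienal
Conditions: (COCl)2, DMSO, CH2Cl2, −78 °C → −40 °C; then Et3N, −78 °C → 0 °C
Reagents that add atoms: none
Why: Swern conditions convert primary triethylsilyl ethers directly into aldehydes while secondary TES and TBS ethers survive, so O7 is unmasked and oxidised in one operation without epimerising C8.

Step 10
Reactants: 16 tributyl(iodomethyl)stannane; 17 4-methoxybenzyl alcohol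
Product: 19 tributyl{[(4-methoxybenzyl)oxy]methyl}stannane, via sodium alkoxide 18 (not isolated)
Conditions: 17, NaH, THF–DMF, 0 °C; then 16, rt
Reagents that add atoms: none
Why: Williamson ether synthesis; the alkoxide displaces iodide from the iodomethylstannane.

Step 11
Reactants: 15 aldehyde; 19 stannane
Product: 21 (2S,3S,4R,5Z,9E)-4-[(tert-butyldimethylsilyl)oxy]-10-iodo-1-[(4-methoxybenzyl)oxy]-5,9-dimethyl-3-[(triethylsilyl)oxy]deca-5,9-dien-2-ol, via alkoxymethyllithium 20 (not isolated)
Conditions: 19, n-BuLi, THF, −78 °C; then 15, −78 °C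
Reagents that add atoms: none
Why: Tin–lithium exchange gives the α-alkoxy organolithium (hydroxymethyl anion equivalent), which adds to the aldehyde faster than it exchanges with the alkenyl iodide. Polar Felkin–Anh addition anti to the α-silyloxy group should give mainly the (2S) carbinol, a centre that is later oxidised and only serves to direct step 15.

Step 12
Reactants: 21 hydroxy PMB ether
Product: 22 (4S)-4-[(1S,2R,3Z,7E)-2-[(tert-butyldimethylsilyl)oxy]-8-iodo-3,7-dimethyl-1-[(triethylsilyl)oxy]octa-3,7-dien-1-yl]-2-(4-methoxyphenyl)-1,3-dioxolane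
Conditions: DDQ, 4 Å molecular sieves, CH2Cl2, 0 °C
Reagents that add atoms: none
Why: Anhydrous DDQ oxidation of the PMB ether gives a benzylic oxocarbenium ion that is trapped by the neighbouring hydroxyl (oxidative acetal formation), which moves the protecting group onto both oxygens.

Step 13
Reactants: 22 acetal
Product: 23 (2S,3S,4R,5Z,9E)-4-[(tert-butyldimethylsilyl)oxy]-10-iodo-2-[(4-methoxybenzyl)oxy]-5,9-dimethyl-3-[(triethylsilyl)oxy]deca-5,9-dien-1-ol
Conditions: i-Bu2AlH, CH2Cl2, −78 °C → 0 °C
Reagents that add atoms: none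
Why: Regioselective reductive opening of the 4-methoxybenzylidene acetal; the aluminium hydride coordinates the less hindered primary oxygen, which becomes the free alcohol, and the PMB ether remains on the secondary oxygen.

Step 14
Reactants: 23 primary alcohol
Product: 24 (2R,3S,4R,5Z,9E)-4-[(tert-butyldimethylsilyl)oxy]-10-iodo-2-[(4-methoxybenzyl)oxy]-5,9-dimethyl-3-[(triethylsilyl)oxy]deca-5,9-dienal
Conditions: DMP, NaHCO3, CH2Cl2, 0 °C → rt
Reagents that add atoms: none
Why: Dess–Martin oxidation under buffered conditions gives the α-alkoxy aldehyde without epimerisation; it is used directly.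

Step 15
Reactants: 24 iodo aldehyde
Product: 25 (1S,2E,6Z,8R,9S,10S)-8-[(tert-butyldimethylsilyl)oxy]-10-[(4-methoxybenzyl)oxy]-3,7-dimethyl-9-[(triethylsilyl)oxy]cyclodeca-2,6-dien-1-ol
Conditions: CrCl2 (10 equiv), NiCl2 (cat.), DMSO, rt, 0.003 M, slow addition
Reagents that add atoms: none
Why: Intramolecular Nozaki–Hiyama–Kishi reaction; the alkenylchromium species formed from the E iodide adds to the aldehyde with retention of alkene geometry and closes the ten-membered ring at C5–C6. Felkin–Anh addition anti to the C7 PMB ether is expected to give the (1S) carbinol, the C6 epimer of the target, which step 16 corrects.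

Step 16
Reactants: 25 macrocyclic alcohol; 26 2-bromoprop-2-enoic acid
Product: 27 (1R,2E,6Z,8R,9S,10S)-8-[(tert-butyldimethylsilyl)oxy]-10-[(4-methoxybenzyl)oxy]-3,7-dimethyl-9-[(triethylsilyl)oxy]cyclodeca-2,6-dien-1-yl 2-bromoprop-2-enoate
Conditions: PPh3, DIAD, toluene, 0 °C; then 25 and 26, 0 °C → rt
Reagents that add atoms: none
Why: Mitsunobu esterification; the acidic carboxylic acid displaces the activated allylic oxygen by SN2 with inversion and sets the (R) configuration of the target at C6. Pre-forming the phosphine–azodicarboxylate adduct keeps free phosphine away from the acrylate.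

Step 17
Reactants: 27 PMB ether
Product: 28 (1R,2E,6Z,8R,9S,10S)-8-[(tert-butyldimethylsilyl)oxy]-10-hydroxy-3,7-dimethyl-9-[(triethylsilyl)oxy]cyclodeca-2,6-dien-1-yl 2-bromoprop-2-enoate
Conditions: DDQ, CH2Cl2–pH 7 buffer, 0 °C
Reagents that add atoms: none
Why: Oxidative cleavage of the PMB ether; silyl ethers, the ring alkenes and the bromoacrylate are inert to DDQ under buffered conditions.

Step 18
Reactants: 28 hydroxy ester
Product: 29 (1R,2E,6Z,8R,9R)-8-[(tert-butyldimethylsilyl)oxy]-3,7-dimethyl-10-oxo-9-[(triethylsilyl)oxy]cyclodeca-2,6-dien-1-yl 2-bromoprop-2-enoate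
Conditions: DMP, NaHCO3, CH2Cl2, 0 °C → rt
Reagents that add atoms: none
Why: Dess–Martin oxidation of the secondary alcohol to the α-acyloxy ketone under non-basic conditions, which protects the acidic C6 hydrogen from epimerisation.

Step 19
Reactants: 29 keto 2-bromoacrylate
Product: 30 (3aR,4R,5R,6Z,10E,11aR)-5-[(tert-butyldimethylsilyl)oxy]-3a-hydroxy-6,10-dimethyl-3-methylidene-4-[(triethylsilyl)oxy]-3a,4,5,8,9,11a-hexahydrocyclodeca[b]furan-2(3H)-one
Conditions: CrCl2 (6 equiv), NiCl2 (cat.), DMF–THF, rt, 0.01 M
Reagents that add atoms: none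
Why: Proposed new method: CrCl2 reduces NiCl2 to zerovalent nickel, which inserts into the C11–Br bond; transmetalation to trivalent chromium gives an alkenylchromium species that adds to the C7 ketone, and the chromium alkoxide is released as the tertiary alcohol on work-up. The closest known reaction type is the intramolecular Nozaki–Hiyama–Kishi addition of alkenyl halides to ketones, together with chromium-mediated couplings of 3-iodoacrylates with aldehydes; new here is an α-(alkoxycarbonyl)alkenyl donor delivered through its own ester tether. The γ-lactone closes in a 5-exo-trig mode, C11 attacking the exocyclic C7=O within the chain C7–C6–O–C12–C11. The new C7 stereocentre is controlled by C6: the tether holds C11 over the ketone face on the side of the C6–O bond, and the ten-membered ring should keep the C5–C6–C7–C8 backbone extended with C8 anti to C5, which gives the trans-fused lactone. The step needs chemoselectivity (C–Br insertion without reductive cleavage of the α-acyloxy ketone or conjugate reactions of the acrylate) and facial selectivity. The mild reducing power of divalent chromium, the intramolecular delivery and dilution secure the first; the fixed C6 configuration and the ring conformation secure the second. The chromium alkoxide of the tertiary carbinol is not basic enough to trigger retro-aldol cleavage or silyl migration.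

Step 20
Reactants: 30 bis-silyl lactone
Product: 31 (3aS,4R,5R,6Z,10E,11aR)-5-[(tert-butyldimethylsilyl)oxy]-3a,4-dihydroxy-6,10-dimethyl-3-methylidene-3a,4,5,8,9,11a-hexahydrocyclodeca[b]furan-2(3H)-one
Conditions: HF·pyridine, pyridine, THF, 0 °C
Reagents that add atoms: none
Why: Selective desilylation; buffered HF·pyridine cleaves a secondary TES ether much faster than a secondary TBS ether, and the conditions are neither basic nor strongly acidic.

Step 21
Reactants: 32 tiglic acid
Product: 33 (2E)-2-methylbut-2-en-1-ol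
Conditions: LiAlH4, Et2O, 0 °C
Reagents that add atoms: none
Why: Hydride reduction of the unsaturated acid by 1,2-addition; the E geometry is retained.

Step 22
Reactants: 33 allylic alcohol
Product: 34 [(2R,3R)-2,3-dimethyloxiran-2-yl]methanol
Conditions: Ti(OiPr)4 (cat.), D-(−)-diisopropyl tartrate (cat.), t-BuOOH, 4 Å molecular sieves, CH2Cl2, −20 °C
Reagents that add atoms: tert-butyl hydroperoxide, CC(C)(C)OO
Why: Sharpless asymmetric epoxidation; with the D-(−)-tartrate the oxygen is delivered to the face that gives the (2R,3R) epoxy alcohol, and the E alkene fixes the cis relation of the two methyl groups.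

Step 23
Reactants: 34 epoxy alcohol
Product: 35 (2S,3R)-2,3-dimethyloxirane-2-carboxylic acid
Conditions: RuCl3 (cat.), NaIO4, CCl4–MeCN–H2O, rt
Reagents that add atoms: water, O
Why: Ruthenium tetroxide oxidation of the primary alcohol to the acid leaves the epoxide intact; the C2 descriptor changes from R to S only through the change in substituent priority.

Step 24
Reactants: 31 C8 alcohol; 35 epoxy acid
Product: 37 (3aR,4R,5R,6Z,10E,11aR)-5-[(tert-butyldimethylsilyl)oxy]-3a-hydroxy-6,10-dimethyl-3-methylidene-2-oxo-2,3,3a,4,5,8,9,11a-octahydrocyclodeca[b]furan-4-yl (2S,3R)-2,3-dimethyloxirane-2-carboxylate, via mixed anhydride 36 (not isolated)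
Conditions: 35, 2,4,6-trichlorobenzoyl chloride, Et3N, THF, rt; then 31, DMAP, toluene, rt
Reagents that add atoms: none
Why: Yamaguchi esterification; the mixed anhydride acylates the hindered secondary C8 hydroxyl under DMAP catalysis, the tertiary C7 hydroxyl does not react, and the α-quaternary acid cannot epimerise.

Step 25
Reactants: 37 TBS ether
Product: 38 (3aR,4R,5R,6Z,10E,11aR)-3a,5-dihydroxy-6,10-dimethyl-3-methylidene-2-oxo-2,3,3a,4,5,8,9,11a-octahydrocyclodeca[b]furan-4-yl (2S,3R)-2,3-dimethyloxirane-2-carboxylate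
Conditions: HF·pyridine, pyridine, THF, 0 °C → rt
Reagents that add atoms: none
Why: Fluoride-mediated cleavage of the allylic TBS ether under buffered, non-basic conditions, which avoids acyl migration from O8, conjugate addition to the methylene lactone and retro-aldol cleavage.

## Compound list

1 | (1S,2R)-3-methylcyclohexa-3,5-diene-1,2-diol | CC1=CC=C[C@H](O)[C@@H]1O | starting material
2 | (1R,6S)-2-methyl-6-[(triethylsilyl)oxy]cyclohexa-2,4-dien-1-ol | CC1=CC=C[C@H](O[Si](CC)(CC)CC)[C@@H]1O | intermediate
3 | tert-butyl(dimethyl){[(1R,6S)-2-methyl-6-[(triethylsilyl)oxy]cyclohexa-2,4-dien-1-yl]oxy}silane | CC1=CC=C[C@H](O[Si](CC)(CC)CC)[C@@H]1O[Si](C)(C)C(C)(C)C | intermediate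
4 | (1R,2R,5R,6S)-5-[(tert-butyldimethylsilyl)oxy]-4-methyl-6-[(triethylsilyl)oxy]cyclohex-3-ene-1,2-diol | CC1=C[C@@H](O)[C@@H](O)[C@H](O[Si](CC)(CC)CC)[C@@H]1O[Si](C)(C)C(C)(C)C | intermediate
5 | (2Z,4R,5R)-4-[(tert-butyldimethylsilyl)oxy]-3-methyl-5-[(triethylsilyl)oxy]hex-2-enedial | O=C/C=C(/C)[C@@H](O[Si](C)(C)C(C)(C)C)[C@@H](O[Si](CC)(CC)CC)C=O | intermediate
6 | (2Z,4R,5S)-4-[(tert-butyldimethylsilyl)oxy]-3-methyl-5-[(triethylsilyl)oxy]hex-2-ene-1,6-diol | OC/C=C(/C)[C@@H](O[Si](C)(C)C(C)(C)C)[C@@H](O[Si](CC)(CC)CC)CO | intermediate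
7 | (2S,3R,4Z)-6-bromo-3-[(tert-butyldimethylsilyl)oxy]-4-methyl-2-[(triethylsilyl)oxy]hex-4-en-1-ol | BrC/C=C(/C)[C@@H](O[Si](C)(C)C(C)(C)C)[C@@H](O[Si](CC)(CC)CC)CO | intermediate
8 | (2Z,4R,5S)-1-bromo-4-[(tert-butyldimethylsilyl)oxy]-3-methyl-5,6-bis[(triethylsilyl)oxy]hex-2-ene | BrC/C=C(/C)[C@@H](O[Si](C)(C)C(C)(C)C)[C@@H](O[Si](CC)(CC)CC)CO[Si](CC)(CC)CC | intermediate
9 | 1-(trimethylsilyl)propyne | CC#C[Si](C)(C)C | starting material
10 | [3-(trimethylsilyl)prop-2-yn-1-yl]lithium | [Li]CC#C[Si](C)(C)C | intermediate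
11 | (5Z,7R,8S)-7-[(tert-butyldimethylsilyl)oxy]-6-methyl-8,9-bis[(triethylsilyl)oxy]-1-(trimethylsilyl)non-5-en-1-yne | C[Si](C)(C)C#CCC/C=C(/C)[C@@H](O[Si](C)(C)C(C)(C)C)[C@@H](O[Si](CC)(CC)CC)CO[Si](CC)(CC)CC | intermediate
12 | (5Z,7R,8S)-7-[(tert-butyldimethylsilyl)oxy]-6-methyl-8,9-bis[(triethylsilyl)oxy]non-5-en-1-yne | C#CCC/C=C(/C)[C@@H](O[Si](C)(C)C(C)(C)C)[C@@H](O[Si](CC)(CC)CC)CO[Si](CC)(CC)CC | intermediate
13 | [(1E,5Z,7R,8S)-7-[(tert-butyldimethylsilyl)oxy]-2,6-dimethyl-8,9-bis[(triethylsilyl)oxy]nona-1,5-dien-1-yl]dimethylalane | C[Al](C)/C=C(\C)CC/C=C(/C)[C@@H](O[Si](C)(C)C(C)(C)C)[C@@H](O[Si](CC)(CC)CC)CO[Si](CC)(CC)CC | intermediate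
14 | (1E,5Z,7R,8S)-7-[(tert-butyldimethylsilyl)oxy]-1-iodo-2,6-dimethyl-8,9-bis[(triethylsilyl)oxy]nona-1,5-diene | I/C=C(\C)CC/C=C(/C)[C@@H](O[Si](C)(C)C(C)(C)C)[C@@H](O[Si](CC)(CC)CC)CO[Si](CC)(CC)CC | intermediate
15 | (2R,3R,4Z,8E)-3-[(tert-butyldimethylsilyl)oxy]-9-iodo-4,8-dimethyl-2-[(triethylsilyl)oxy]nona-4,8-dienal | I/C=C(\C)CC/C=C(/C)[C@@H](O[Si](C)(C)C(C)(C)C)[C@@H](O[Si](CC)(CC)CC)C=O | intermediate
16 | tributyl(iodomethyl)stannane | CCCC[Sn](CCCC)(CCCC)CI | starting material
17 | 4-methoxybenzyl alcohol | COc1ccc(CO)cc1 | starting material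
18 | sodium (4-methoxyphenyl)methanolate | [Na+].[O-]Cc1ccc(OC)cc1 | intermediate
19 | tributyl{[(4-methoxybenzyl)oxy]methyl}stannane | CCCC[Sn](CCCC)(CCCC)COCc1ccc(OC)cc1 | intermediate
20 | {[(4-methoxybenzyl)oxy]methyl}lithium | [Li]COCc1ccc(OC)cc1 | intermediate
21 | (2S,3S,4R,5Z,9E)-4-[(tert-butyldimethylsilyl)oxy]-10-iodo-1-[(4-methoxybenzyl)oxy]-5,9-dimethyl-3-[(triethylsilyl)oxy]deca-5,9-dien-2-ol | I/C=C(\C)CC/C=C(/C)[C@@H](O[Si](C)(C)C(C)(C)C)[C@@H](O[Si](CC)(CC)CC)[C@@H](O)COCc1ccc(OC)cc1 | intermediate
22 | (4S)-4-[(1S,2R,3Z,7E)-2-[(tert-butyldimethylsilyl)oxy]-8-iodo-3,7-dimethyl-1-[(triethylsilyl)oxy]octa-3,7-dien-1-yl]-2-(4-methoxyphenyl)-1,3-dioxolane (acetal carbon: mixture of epimers) | I/C=C(\C)CC/C=C(/C)[C@@H](O[Si](C)(C)C(C)(C)C)[C@@H](O[Si](CC)(CC)CC)[C@@H]1COC(c2ccc(OC)cc2)O1 | intermediate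
23 | (2S,3S,4R,5Z,9E)-4-[(tert-butyldimethylsilyl)oxy]-10-iodo-2-[(4-methoxybenzyl)oxy]-5,9-dimethyl-3-[(triethylsilyl)oxy]deca-5,9-dien-1-ol | I/C=C(\C)CC/C=C(/C)[C@@H](O[Si](C)(C)C(C)(C)C)[C@@H](O[Si](CC)(CC)CC)[C@@H](OCc1ccc(OC)cc1)CO | intermediate
24 | (2R,3S,4R,5Z,9E)-4-[(tert-butyldimethylsilyl)oxy]-10-iodo-2-[(4-methoxybenzyl)oxy]-5,9-dimethyl-3-[(triethylsilyl)oxy]deca-5,9-dienal | I/C=C(\C)CC/C=C(/C)[C@@H](O[Si](C)(C)C(C)(C)C)[C@@H](O[Si](CC)(CC)CC)[C@@H](OCc1ccc(OC)cc1)C=O | intermediate
25 | (1S,2E,6Z,8R,9S,10S)-8-[(tert-butyldimethylsilyl)oxy]-10-[(4-methoxybenzyl)oxy]-3,7-dimethyl-9-[(triethylsilyl)oxy]cyclodeca-2,6-dien-1-ol | O[C@H]1/C=C(\C)CC/C=C(/C)[C@@H](O[Si](C)(C)C(C)(C)C)[C@@H](O[Si](CC)(CC)CC)[C@H]1OCc2ccc(OC)cc2 | intermediate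
26 | 2-bromoprop-2-enoic acid (2-bromoacrylic acid) | C=C(Br)C(=O)O | starting material
27 | (1R,2E,6Z,8R,9S,10S)-8-[(tert-butyldimethylsilyl)oxy]-10-[(4-methoxybenzyl)oxy]-3,7-dimethyl-9-[(triethylsilyl)oxy]cyclodeca-2,6-dien-1-yl 2-bromoprop-2-enoate | C=C(Br)C(=O)O[C@@H]1/C=C(\C)CC/C=C(/C)[C@@H](O[Si](C)(C)C(C)(C)C)[C@@H](O[Si](CC)(CC)CC)[C@H]1OCc2ccc(OC)cc2 | intermediate
28 | (1R,2E,6Z,8R,9S,10S)-8-[(tert-butyldimethylsilyl)oxy]-10-hydroxy-3,7-dimethyl-9-[(triethylsilyl)oxy]cyclodeca-2,6-dien-1-yl 2-bromoprop-2-enoate | C=C(Br)C(=O)O[C@@H]1/C=C(\C)CC/C=C(/C)[C@@H](O[Si](C)(C)C(C)(C)C)[C@@H](O[Si](CC)(CC)CC)[C@H]1O | intermediate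
29 | (1R,2E,6Z,8R,9R)-8-[(tert-butyldimethylsilyl)oxy]-3,7-dimethyl-10-oxo-9-[(triethylsilyl)oxy]cyclodeca-2,6-dien-1-yl 2-bromoprop-2-enoate | C=C(Br)C(=O)O[C@@H]1/C=C(\C)CC/C=C(/C)[C@@H](O[Si](C)(C)C(C)(C)C)[C@@H](O[Si](CC)(CC)CC)C1=O | intermediate
30 | (3aR,4R,5R,6Z,10E,11aR)-5-[(tert-butyldimethylsilyl)oxy]-3a-hydroxy-6,10-dimethyl-3-methylidene-4-[(triethylsilyl)oxy]-3a,4,5,8,9,11a-hexahydrocyclodeca[b]furan-2(3H)-one | C=C1C(=O)O[C@@H]2/C=C(\C)CC/C=C(/C)[C@@H](O[Si](C)(C)C(C)(C)C)[C@@H](O[Si](CC)(CC)CC)[C@@]12O | intermediate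
31 | (3aS,4R,5R,6Z,10E,11aR)-5-[(tert-butyldimethylsilyl)oxy]-3a,4-dihydroxy-6,10-dimethyl-3-methylidene-3a,4,5,8,9,11a-hexahydrocyclodeca[b]furan-2(3H)-one | C=C1C(=O)O[C@@H]2/C=C(\C)CC/C=C(/C)[C@@H](O[Si](C)(C)C(C)(C)C)[C@@H](O)[C@@]12O | intermediate
32 | tiglic acid, (2E)-2-methylbut-2-enoic acid | C/C=C(\C)C(=O)O | starting material
33 | (2E)-2-methylbut-2-en-1-ol | C/C=C(\C)CO | intermediate
34 | [(2R,3R)-2,3-dimethyloxiran-2-yl]methanol | OC[C@@]1(C)O[C@@H]1C | intermediate
35 | (2S,3R)-2,3-dimethyloxirane-2-carboxylic acid | OC(=O)[C@@]1(C)O[C@@H]1C | intermediate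
36 | (2S,3R)-2,3-dimethyloxirane-2-carboxylic 2,4,6-trichlorobenzoic anhydride | O=C(OC(=O)[C@@]1(C)O[C@@H]1C)c1c(Cl)cc(Cl)cc1Cl | intermediate
37 | (3aR,4R,5R,6Z,10E,11aR)-5-[(tert-butyldimethylsilyl)oxy]-3a-hydroxy-6,10-dimethyl-3-methylidene-2-oxo-2,3,3a,4,5,8,9,11a-octahydrocyclodeca[b]furan-4-yl (2S,3R)-2,3-dimethyloxirane-2-carboxylate | C=C1C(=O)O[C@@H]2/C=C(\C)CC/C=C(/C)[C@@H](O[Si](C)(C)C(C)(C)C)[C@@H](OC(=O)[C@@]3(C)O[C@@H]3C)[C@@]12O | intermediate
38 | (3aR,4R,5R,6Z,10E,11aR)-3a,5-dihydroxy-6,10-dimethyl-3-methylidene-2-oxo-2,3,3a,4,5,8,9,11a-octahydrocyclodeca[b]furan-4-yl (2S,3R)-2,3-dimethyloxirane-2-carboxylate | C=C1C(=O)O[C@@H]2/C=C(\C)CC/C=C(/C)[C@@H](O)[C@@H](OC(=O)[C@@]3(C)O[C@@H]3C)[C@@]12O | target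

## Step count and least certain steps

Total: 25 steps. Longest linear sequence: 21 steps from 1 to 38 (steps 1–9, 11–20, 24, 25).

**Step 19 (key step).** The alkenylchromium species may be protonated (simple loss of bromine), the nickel intermediate may homocouple, or the addition may take the other ketone face and give the cis-fused lactone. α-Metallated acrylates have not been established as donors in this ring closure, and facial control rests on the conformation of a medium ring. The fallback uses known reactions and runs from 25 to 30. Alcohol 25 is esterified with acetic acid under the Mitsunobu conditions of step 16 to give the inverted acetate F1. DDQ removes the PMB group to give the hydroxy acetate F2, and Dess–Martin oxidation gives the keto acetate F3. Excess ethynylmagnesium bromide adds to the C7 ketone and cleaves the acetate, giving the ethynyl diol F4. Palladium-catalysed cyclocarbonylation of this homopropargylic alcohol (PdCl2, SnCl2, PPh3, CO, MeCN) then closes the α-methylene lactone to 30. The facial selectivity of the acetylide addition is the weak point of this detour.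

**Step 15 (macrocyclisation).** Intermolecular coupling can outrun ring closure, and the Felkin–Anh preference at C6 may be overridden by the strain of the ten-membered transition state, giving poor or reversed facial selectivity. Dilution addresses the first. The second needs no repair of the ring closure, since the other outcome is also productive. If 24 closes mainly to the (1R) carbinol F5, that epimer already has the C6 configuration of the target. It is esterified with retention (26, DCC, DMAP, CH2Cl2) and rejoins the route at 27, replacing the inverting esterification by a retentive one.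

**Step 16 (inverting esterification).** Elimination to a triene, allylic transposition, or addition of the phosphine to the bromoacrylate may compete with SN2 displacement at a hindered ring carbinol. The fallback sets out from 25: Dess–Martin oxidation gives the enone F6, and 1,2-reduction (NaBH4, CeCl3·7H2O, MeOH, −78 °C, or an oxazaborolidine-catalysed borane reduction if substrate control is poor) gives the carbinol F5. Carbodiimide esterification with 26 then returns to 27.

**Step 4 (differentiation of the two primary alcohols).** Bromination of the saturated alcohol, or intramolecular ether formation between the free hydroxyl and the new allylic bromide, may erode selectivity. The fallback runs from 6 to 8: MnO2 oxidises only the allylic alcohol to the hydroxy enal F7; TESOTf/2,6-lutidine gives the silyl ether F8; NaBH4 reduces the enal to the allylic alcohol F9; CBr4/PPh3 gives 8.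

## Further compounds

F1 | step 19 | (1R,2E,6Z,8R,9S,10S)-8-[(tert-butyldimethylsilyl)oxy]-10-[(4-methoxybenzyl)oxy]-3,7-dimethyl-9-[(triethylsilyl)oxy]cyclodeca-2,6-dien-1-yl acetate | CC(=O)O[C@@H]1/C=C(\C)CC/C=C(/C)[C@@H](O[Si](C)(C)C(C)(C)C)[C@@H](O[Si](CC)(CC)CC)[C@H]1OCc2ccc(OC)cc2
F2 | step 19 | (1R,2E,6Z,8R,9S,10S)-8-[(tert-butyldimethylsilyl)oxy]-10-hydroxy-3,7-dimethyl-9-[(triethylsilyl)oxy]cyclodeca-2,6-dien-1-yl acetate | CC(=O)O[C@@H]1/C=C(\C)CC/C=C(/C)[C@@H](O[Si](C)(C)C(C)(C)C)[C@@H](O[Si](CC)(CC)CC)[C@H]1O
F3 | step 19 | (1R,2E,6Z,8R,9R)-8-[(tert-butyldimethylsilyl)oxy]-3,7-dimethyl-10-oxo-9-[(triethylsilyl)oxy]cyclodeca-2,6-dien-1-yl acetate | CC(=O)O[C@@H]1/C=C(\C)CC/C=C(/C)[C@@H](O[Si](C)(C)C(C)(C)C)[C@@H](O[Si](CC)(CC)CC)C1=O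
F4 | step 19 | (1R,2R,3E,7Z,9R,10R)-9-[(tert-butyldimethylsilyl)oxy]-1-ethynyl-4,8-dimethyl-10-[(triethylsilyl)oxy]cyclodeca-3,7-diene-1,2-diol | O[C@@H]1/C=C(\C)CC/C=C(/C)[C@@H](O[Si](C)(C)C(C)(C)C)[C@@H](O[Si](CC)(CC)CC)[C@@]1(O)C#C
F5 | step 15 | (1R,2E,6Z,8R,9S,10S)-8-[(tert-butyldimethylsilyl)oxy]-10-[(4-methoxybenzyl)oxy]-3,7-dimethyl-9-[(triethylsilyl)oxy]cyclodeca-2,6-dien-1-ol | O[C@@H]1/C=C(\C)CC/C=C(/C)[C@@H](O[Si](C)(C)C(C)(C)C)[C@@H](O[Si](CC)(CC)CC)[C@H]1OCc2ccc(OC)cc2
F6 | step 16 | (2E,6Z,8R,9S,10R)-8-[(tert-butyldimethylsilyl)oxy]-10-[(4-methoxybenzyl)oxy]-3,7-dimethyl-9-[(triethylsilyl)oxy]cyclodeca-2,6-dien-1-one | O=C1/C=C(\C)CC/C=C(/C)[C@@H](O[Si](C)(C)C(C)(C)C)[C@@H](O[Si](CC)(CC)CC)[C@H]1OCc2ccc(OC)cc2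
F7 | step 4 | (2Z,4R,5S)-4-[(tert-butyldimethylsilyl)oxy]-6-hydroxy-3-methyl-5-[(triethylsilyl)oxy]hex-2-enal | O=C/C=C(/C)[C@@H](O[Si](C)(C)C(C)(C)C)[C@@H](O[Si](CC)(CC)CC)CO
F8 | step 4 | (2Z,4R,5S)-4-[(tert-butyldimethylsilyl)oxy]-3-methyl-5,6-bis[(triethylsilyl)oxy]hex-2-enal | O=C/C=C(/C)[C@@H](O[Si](C)(C)C(C)(C)C)[C@@H](O[Si](CC)(CC)CC)CO[Si](CC)(CC)CC
F9 | step 4 | (2Z,4R,5S)-4-[(tert-butyldimethylsilyl)oxy]-3-methyl-5,6-bis[(triethylsilyl)oxy]hex-2-en-1-ol | OC/C=C(/C)[C@@H](O[Si](C)(C)C(C)(C)C)[C@@H](O[Si](CC)(CC)CC)CO[Si](CC)(CC)CC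
A1 | alternative 1 | ten-membered (1(10)Z,4E)-dien-9-one with a C6,C7 acetonide, a C8 4-methoxybenzyl ether and a 3-(triethylsilyloxy)prop-1-en-2-yl group on C7 | C=C(CO[Si](CC)(CC)CC)[C@@]12OC(C)(C)O[C@@H]1/C=C(\C)CC/C=C(/C)C(=O)[C@H]2OCc1ccc(OC)cc1
A2 | alternative 2 | ten-membered C7,C8 trans-diol with a C6 triethylsilyl ether, a C9 tert-butyldimethylsilyl ether and a 2,2-dimethyl-1,3-dioxan-5-yl group on C7 | CC1(C)OCC(CO1)[C@@]2(O)[C@H](O[Si](CC)(CC)CC)/C=C(\C)CC/C=C(/C)[C@@H](O[Si](C)(C)C(C)(C)C)[C@H]2O
A3 | alternative 3 | ten-membered 7-hydroxy-6,12-lactone lacking the C13 methylene, with a C8 4-methoxybenzyl ether and a C9 tert-butyldimethylsilyl ether | O=C1C[C@@]2(O)[C@H](O1)/C=C(\C)CC/C=C(/C)[C@@H](O[Si](C)(C)C(C)(C)C)[C@H]2OCc3ccc(OC)cc3
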